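**Strategy**

With the ring numbered as a cyclohex-2-en-1-one (C2 bears CH2OTig, C4 OTig, C5 isopropyl, C6 OAc), the route rests on cutting the enone bond C2=C3 and the bond C5–C6 at once. The ketone C1 with its α-carbons C2 and C6 is an acetone 1,3-bis-nucleophile (acetoxyacetone); C3–C4–C5 is an enal 1,3-bis-electrophile carrying the C4 oxygen as a silyl enol ether. A chiral primary amine unites them in a Michael/aldol-condensation [3+3] annulation that sets C5 by catalyst control and funnels the labile C4 and C6 centres into the all-trans ring. Desilylation, Morita–Baylis–Hillman hydroxymethylation at C2 and a double Mitsunobu reaction with tiglic acid, inverting C4, complete the target.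

Key step: step 2

Assumption: the cinchona primary amine is used as the pseudo-enantiomer that directs the enamine to the Si face of C3 of enal 3 (giving 5R in 6).

**Route**

Step 1
Reactants: 1 isobutyraldehyde (2-methylpropanal); 2 (tert-butyldimethylsilyloxy)acetaldehyde
Product: 3 (Z)-2-[(tert-butyldimethylsilyl)oxy]-4-methylpent-2-enal
Conditions: pyrrolidine (20 mol %), PhCO2H (20 mol %), 1 (5 equiv), slow addition of 2, CH2Cl2, rt
Reagents that add atoms: none
Why: Amine-catalysed cross-aldol (Mannich-type) condensation, in which the enamine of 2 adds to the iminium ion of 1 (which cannot self-condense to an enal) and β-elimination of pyrrolidine should give the enal as its thermodynamic Z isomer (CHO trans to isopropyl); no stereocentre is formed.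

Step 2
Reactants: 3 (Z)-2-[(tert-butyldimethylsilyl)oxy]-4-methylpent-2-enal; 4 acetoxyacetone (2-oxopropyl acetate)
Product: 6 (4R,5R,6R)-6-acetoxy-4-[(tert-butyldimethylsilyl)oxy]-5-isopropylcyclohex-2-en-1-one, via keto aldehyde 5 (not isolated)
Conditions: 9-amino-9-deoxy-epi-quinine or 9-amino-9-deoxy-epi-quinidine (20 mol %, whichever gives the 5R enone), TFA (40 mol %), 4 (3 equiv), toluene, 40 °C
Reagents that add atoms: none
Why: Proposed new method: the primary amine converts enal 3 into an α-silyloxy iminium ion and ketone 4 into its more substituted, acetoxy-bearing enamine, whose carbon adds to the iminium β-carbon to form C5–C6 (Michael step, keto aldehyde 5); the methyl-ketone enamine (or enol) of 5 then attacks the aldehyde iminium carbon in a 6-(enolendo)-exo-trig aldol/Mannich closure, and elimination of the amine (or water) creates C2=C3. The closest known reaction types are the amine-catalysed Robinson-type formal carbo-[3+3] annulations of enals with ketone 1,3-bis-nucleophiles (Michael/aldol or Michael/Knoevenagel condensation) and the iminium activation of α-branched and α-acyloxy enals by cinchona primary amines; what is new is the pairing of an α-oxy ketone donor with an α-oxy enal acceptor. C5 is set by catalyst control (one face of the iminium β-carbon is shielded; attack on the Si face of C3 of 3 is required). C4 and C6 are both labile while the ring forms (C4 by enamine–iminium tautomerism of the α-silyloxy aldehyde, C6 by enolisation of the α-acetoxy ketone), so a chair-like closure with OTBS, isopropyl and OAc all equatorial, followed by equilibration at C6, should funnel the epimers of 5 into the 4,5-trans-5,6-trans isomer 6. The step needs Michael addition through the oxygenated α-carbon of 4 (favoured, as with hydroxyacetone-type donors, by the oxygen substituent on the enamine) and 1,4- in preference to 1,2-addition, which iminium activation of the trisubstituted enal should secure.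

Step 3
Reactants: 6 (4R,5R,6R)-6-acetoxy-4-[(tert-butyldimethylsilyl)oxy]-5-isopropylcyclohex-2-en-1-one
Product: 7 (4R,5S,6R)-6-acetoxy-4-hydroxy-5-isopropylcyclohex-2-en-1-one
Conditions: HF·pyridine, pyridine, THF, 0 °C to rt
Reagents that add atoms: none
Why: Fluoride-mediated cleavage of the secondary silyl ether (HF buffered by pyridine) should free the C4 hydroxyl without touching the acetate or the enone, and no stereocentre is altered (the descriptor at C5 changes only through priorities).

Step 4
Reactants: 7 (4R,5S,6R)-6-acetoxy-4-hydroxy-5-isopropylcyclohex-2-en-1-one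
Product: 8 (4R,5S,6R)-6-acetoxy-4-hydroxy-2-(hydroxymethyl)-5-isopropylcyclohex-2-en-1-one
Conditions: 37% aq. CH2O (3 equiv), DMAP (0.3 equiv), THF, rt
Reagents that add atoms: formaldehyde, C=O
Why: Morita–Baylis–Hillman reaction, in which DMAP adds to C3, the C2 enolate is hydroxymethylated by formaldehyde and the catalyst is expelled, so that only C2 is functionalised and no stereocentre is formed or changed.

Step 5
Reactants: 8 (4R,5S,6R)-6-acetoxy-4-hydroxy-2-(hydroxymethyl)-5-isopropylcyclohex-2-en-1-one; 9 tiglic acid ((E)-2-methylbut-2-enoic acid)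
Product: 11 (4S,5S,6R)-6-acetoxy-5-isopropyl-4-[(E)-2-methylbut-2-enoyloxy]-2-{[(E)-2-methylbut-2-enoyloxy]methyl}cyclohex-2-en-1-one (CNP0218511.1), via primary monotiglate 10 (not isolated)
Conditions: PPh3 (3 equiv), DIAD (3 equiv), 9 (3 equiv), toluene, 0 °C to rt
Reagents that add atoms: none
Why: Double Mitsunobu esterification, in which the primary alcohol is esterified first and the C4 oxyphosphonium ion is then displaced by tiglate in an SN2 reaction with inversion, which should turn the 4,5-trans alcohol into the required 4,5-cis (4S) tiglate while C5 and C6 stay untouched.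

**Compound list**

1 | isobutyraldehyde (2-methylpropanal) | CC(C)C=O | starting material
2 | (tert-butyldimethylsilyloxy)acetaldehyde | O=CCO[Si](C)(C)C(C)(C)C | starting material
3 | (Z)-2-[(tert-butyldimethylsilyl)oxy]-4-methylpent-2-enal | CC(C)/C=C(/C=O)O[Si](C)(C)C(C)(C)C | intermediate
4 | acetoxyacetone (2-oxopropyl acetate) | CC(=O)COC(C)=O | starting material
5 | (2S,3R,4R)-4-acetoxy-2-[(tert-butyldimethylsilyl)oxy]-3-isopropyl-5-oxohexanal (productive epimer; C2 and C4 equilibrate in the flask) | O=C[C@@H](O[Si](C)(C)C(C)(C)C)[C@H](C(C)C)[C@@H](OC(C)=O)C(C)=O | intermediate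
6 | (4R,5R,6R)-6-acetoxy-4-[(tert-butyldimethylsilyl)oxy]-5-isopropylcyclohex-2-en-1-one (4,5-trans, 5,6-trans) | C1=C[C@@H](O[Si](C)(C)C(C)(C)C)[C@H](C(C)C)[C@@H](OC(C)=O)C1=O | intermediate
7 | (4R,5S,6R)-6-acetoxy-4-hydroxy-5-isopropylcyclohex-2-en-1-one | C1=C[C@@H](O)[C@H](C(C)C)[C@@H](OC(C)=O)C1=O | intermediate
8 | (4R,5S,6R)-6-acetoxy-4-hydroxy-2-(hydroxymethyl)-5-isopropylcyclohex-2-en-1-one | OCC1=C[C@@H](O)[C@H](C(C)C)[C@@H](OC(C)=O)C1=O | intermediate
9 | tiglic acid ((E)-2-methylbut-2-enoic acid) | C/C=C(\C)C(=O)O | starting material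
10 | (4R,5S,6R)-6-acetoxy-4-hydroxy-5-isopropyl-2-{[(E)-2-methylbut-2-enoyloxy]methyl}cyclohex-2-en-1-one | C/C=C(\C)C(=O)OCC1=C[C@@H](O)[C@H](C(C)C)[C@@H](OC(C)=O)C1=O | intermediate
11 | (4S,5S,6R)-6-acetoxy-5-isopropyl-4-[(E)-2-methylbut-2-enoyloxy]-2-{[(E)-2-methylbut-2-enoyloxy]methyl}cyclohex-2-en-1-one (4,5-cis, 5,6-trans) | C/C=C(\C)C(=O)OCC1=C[C@H](OC(=O)/C(C)=C/C)[C@H](C(C)C)[C@@H](OC(C)=O)C1=O | target

**Step count**

Total steps: 5. Longest linear sequence: 5 steps (1 → 3 → 6 → 7 → 8 → 11).

**Steps most likely to fail**

Step 2 (proposed new method). The conjugate addition to the trisubstituted, captodative enal may be sluggish. The Michael step may leak through the methyl-side enamine of 4, leading after condensation to the 2-acetoxy regioisomer. The catalyst amine may be acetylated by 4, or facial discrimination at C5 may be poor. Fallback by known chemistry only, setting out from 1 and coming back at 6: Wittig olefination of 1 with (triphenylphosphoranylidene)acetaldehyde gives (E)-4-methylpent-2-enal F1. Iminium-catalysed Michael addition of tert-butyl acetoacetate to F1, using the enantiomer of α,α-bis[3,5-bis(trifluoromethyl)phenyl]prolinol trimethylsilyl ether that gives the 3R adduct, gives tert-butyl (3R)-2-acetyl-3-isopropyl-5-oxopentanoate F2. On addition of TsOH at 80 °C in the same pot, F2 undergoes aldol condensation, loss of isobutene and decarboxylation to (S)-5-isopropylcyclohex-2-en-1-one F3, so the same two ring bonds are made by the established β-keto ester/enal annulation. Isopropenyl acetate/TsOH gives the linear dienyl acetate (S)-5-isopropylcyclohexa-1,3-dien-1-yl acetate F4. γ-Hydroxylation with mCPBA, anti to the isopropyl group, gives (4R,5S)-4-hydroxy-5-isopropylcyclohex-2-en-1-one F5. TBSCl/imidazole gives (4R,5S)-4-[(tert-butyldimethylsilyl)oxy]-5-isopropylcyclohex-2-en-1-one F6. α'-Acetoxylation with Mn(OAc)3 (trivalent manganese) in refluxing benzene, trans to the C5 substituent, returns 6.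

Step 5. Displacement at the hindered allylic C4 oxyphosphonium ion may be slow, so that elimination towards a dienone (and aromatisation) or acylation with retention competes. Fallback replacing the redox condensation by acylation and sulfonate displacement, setting out from 8 and coming back at 11: tigloyl chloride with 2,4,6-collidine at −40 °C acylates only the primary alcohol to give 10 (here isolated). MsCl/Et3N converts 10 into (4R,5R,6R)-6-acetoxy-5-isopropyl-4-(methanesulfonyloxy)-2-{[(E)-2-methylbut-2-enoyloxy]methyl}cyclohex-2-en-1-one F8. Cesium tiglate (from 9 and Cs2CO3) with 18-crown-6 in toluene displaces the mesylate with inversion to give 11.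

Step 4. Addition of the amine catalyst to the γ-substituted β-carbon may be slow, and hydrolysis or transfer of the acetate may compete in the basic aqueous medium. Fallback through a cross-coupling, setting out from 7 and coming back at 8: α-iodination (I2, pyridine, CH2Cl2) gives (4S,5S,6R)-6-acetoxy-4-hydroxy-2-iodo-5-isopropylcyclohex-2-en-1-one F7. Stille coupling of F7 with (tributylstannyl)methanol [Pd(PPh3)4, zerovalent palladium, dioxane, 80 °C] returns 8.

**Further compounds**

F1 | step 2 | (E)-4-methylpent-2-enal | CC(C)/C=C/C=O
F2 | step 2 | tert-butyl (3R)-2-acetyl-3-isopropyl-5-oxopentanoate (C2 epimers) | O=CC[C@H](C(C)C)C(C(=O)OC(C)(C)C)C(C)=O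
F3 | step 2 | (S)-5-isopropylcyclohex-2-en-1-one | C1=CC[C@H](C(C)C)CC1=O
F4 | step 2 | (S)-5-isopropylcyclohexa-1,3-dien-1-yl acetate | CC(=O)OC1=CC=C[C@H](C(C)C)C1
F5 | step 2 | (4R,5S)-4-hydroxy-5-isopropylcyclohex-2-en-1-one | C1=C[C@@H](O)[C@H](C(C)C)CC1=O
F6 | step 2 | (4R,5S)-4-[(tert-butyldimethylsilyl)oxy]-5-isopropylcyclohex-2-en-1-one | C1=C[C@@H](O[Si](C)(C)C(C)(C)C)[C@H](C(C)C)CC1=O
F7 | step 4 | (4S,5S,6R)-6-acetoxy-4-hydroxy-2-iodo-5-isopropylcyclohex-2-en-1-one | IC1=C[C@@H](O)[C@H](C(C)C)[C@@H](OC(C)=O)C1=O
F8 | step 5 | (4R,5R,6R)-6-acetoxy-5-isopropyl-4-(methanesulfonyloxy)-2-{[(E)-2-methylbut-2-enoyloxy]methyl}cyclohex-2-en-1-one | C/C=C(\C)C(=O)OCC1=C[C@@H](OS(C)(=O)=O)[C@H](C(C)C)[C@@H](OC(C)=O)C1=O
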